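A fit that carries the step of Z with E into L hands you a constant for it, whether or not Wednesday's run holds one.

| setting | Wednesday's | flask |
|---|---|---|
| Z | 1 M | 1.0 M |
| remark | the very flask that is asked about, followed so far |  |
| time |  | 10 min |

Wednesday's run (percent of the Z charged)

| time / min | Z / % | E / % | J / % |
|---|---|---|---|
| 0.200 | 98.1 | 1.2 | 1.1 |
| 0.667 | 87.7 | 7.8 | 5.3 |
| 1.00 | 82.9 | 10.8 | 5.6 |
| 1.50 | 72.4 | 17.9 | 10.9 |
| 2.50 | 58.4 | 24.6 | 15.1 |
| 3.00 | 53.7 | 28.8 | 15.4 |
| 4.00 | 43.9 | 35.5 | 18.8 |

(scatter of a reading: 1 percentage point)

- percentages count the Z that a species holds: one L counts as two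
- candidate steps: Z -> E; Z -> J; Z + E -> L

* concentration of Z at 10 min, in M
* concentration of E at 10 min, in M
* concentration of J at 10 min, in M

The bench rule is simpler: take the decay constant, the logarithm of charge over Z remaining, divided by the time, 0.206 min⁻¹ from the last reading. It leaves 12.8% of the Z charged at 10 min, whatever the charge, if the loss is first order. Splitting the Z consumed as E and J stood at 4.00 min, my first round gives Z 0.128 M, E 0.570 M and J 0.302 M.

The rule's border is the step into L, which depends on the charge. The balance of that reading is short by 1.8 percentage points, with 1 point on each reading. If all of it is L, which counts double, the step took 1.60% of the Z consumed. Putting the first answers back in, the product of Z and E at 10 min is 0.467 of its value at 4.00 min, so I keep my round.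

The forecast gives Z 0.127 M, E 0.535 M and J 0.29 M. Its E lies below mine, since the gap “hints at a small amount of L”.

The flask gives Z 0.129 M, E 0.549 M and J 0.311 M, so 13% of its Z is still unreacted.

    Z → E (k = 0.130 min⁻¹)
    Z → J (k = 0.0730 min⁻¹)
    Z + E → L (k = 0.00480 M⁻¹ min⁻¹)

The step into L moves Z very little here. For the neighbouring flask charged with 0.40 M of Z, the decay constant gives 0.0510 M at 10 min. That flask holds 0.0522 M of Z, which is 13.0% of its charge, with 0.221 M of E and 0.125 M of J. Its L holds 0.454% of its charge, against 1.13% in the first flask.

The data were computed on assumed constants; noise was put on by code.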